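Readings and results are calculated for substances that don't exist; scatter was added.

Start with a subtraction: in Saturday's run at 8.00 h, c(substrate) reads 65.4% of its charge and target 16.2%, so 18.4% stands in neither column.

common to all: substrate 0.10 M

| charge | reagent in the second phase | remark | time | volume of the second phase over the first |
|---|---|---|---|---|
| Saturday's | 0.30 M | run made earlier |  |  |
| flask | 0.200 M |  | 40 h | 0.25 |

Saturday's run (percent of the substrate charged)

| time / h | target / % | substrate / % |
|---|---|---|
| 0.667 | 0.1 | 97.7 |
| 1.33 | 0.7 | 95.8 |
| 3.00 | 4.3 | 88.6 |
| 8.00 | 16.2 | 65.4 |

(each reading ± 0.3 percentage points)

- in the second phase: reagent in the second phase; everything else is in the first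
- charges count per volume of the first phase; a concentration in a rate is the amount of a species over the volume of its own phase; every rate counts per litre of the first phase
- the numbers in the tables scatter by 0.3 percentage points (one standard deviation)
- the earlier runs hold the two phases in the same ratio of volumes as the flask asked about

* target at 40 h, in percent of the substrate charged
* the change that raises the amount of target at 40 h, in percent of the substrate charged most ("none" if none brings more than 2 percentage points) (elm / birch / none)
* amount of target at 40 h, in percent of the substrate charged, after elm

- elm: doubling the transfer coefficient of the reagent in the second phase, all else as stated
- birch: doubling the amount of reagent in the second phase, all else as stated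

Take the substrate as the limiting reagent, since the flask is charged with 0.10 M of it against 0.200 M of reagent in the second phase, and keep its books. Of the substrate lost in Saturday's run by 8.00 h, the target share, meaning target formed over substrate lost, reads 46.8%, scatter included.

Here is my own reckoning for the flask. A first-order decay constant read off that same reading, 0.0531 /h, leaves in this reckoning 12.0% of the substrate at 40 h. Go round once more: the flask is charged with 0.667 times Saturday's reagent in the second phase, so I scale the constant to 0.0354 /h, which leaves 24.3% in the reckoning. Holding the target share at its Saturday reading, the substrate lost yields 35.5% of target, in percent of the substrate charged. Birch doubles the constant and gives 44.0%; elm has no term here, so I choose birch.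

The forecast says 58%, higher than mine, with 83% after elm and birch as best, reasoning that “Substrate plus target falls short of 100%, so an intermediate builds up”.

The flask gives 26.0% of target at 40 h. Birch adds 3.6 percentage points and elm 0.87 points, which makes 26.9% after elm, and the best change is birch.

    reagent in the reaction phase ⇌ reagent in the second phase, rate k1*([reagent in the reaction phase] - [reagent in the second phase]/K1) per volume of the first phase (partition coefficient = 11.0, kL = 0.200 /h)
    substrate + reagent in the reaction phase → target (k = 0.710 /M/h)
    reagent in the reaction phase + target → over-reacted product (k = 0.280 /M/h)
    substrate ⇌ dormant form (K = 1.10, k = 0.0220 /h)
    substrate + target → side product (k = 0.420 /M/h)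
    substrate → decomposition product (k = 5.80 × 10⁻⁵ /h)

At 40 h the flask has 17.7% of its substrate left and, with substrate in the dormant form counted as lost, a target share of 31.6%, lower than the 46.8% read in Saturday's run at 8.00 h. Now take the neighbouring flask with a quarter of the substrate, 0.025 M. My constant holds no substrate charge, so the reckoning gives 35.5% again. At 40 h that neighbour gives 36.7% of target with 17.4% of its substrate left, a target share of 44.4%. Its side product holds 7.44% of the substrate charged, against 23.0% in the flask.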